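**Plan**
- Retrosynthesis: the C3–H bond of ring A is traced back to C3–NH2 (reductive deamination). The five C–Br bonds (C4, C5, C6 of ring A; C2′, C4′ of ring B) are then cut together. The amine goes back to a nitro group, and the diaryl ether bond at C1 is cut last, to an aryl bromide and phenol.
- Forward: both benzene rings are bought and none is built. Ring A (as 2-bromo-6-nitroanisole) and ring B (as phenol) are joined by copper-catalysed C–O coupling, the nitro group is hydrogenated, all five bromines are introduced in one operation, and the amine is removed.
- Enabling feature (ring A: C1 O-aryl, C2 OMe, C3 H, C4–C6 Br; ring B: C1′ O, C2′ and C4′ Br): C3 is the only C–H of ring A and lies ortho to OMe. An NH2 parked there shields it and makes C4 (ortho) and C6 (para) fast sites, while C5 is para to OMe. On ring B the ether oxygen directs to C4′ and C2′, and C6′ ends up meta to two bromines.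
- Stereochemistry: the target has no stereocentre; only the regiochemistry of bromination has to be controlled.

Key step: step 3

Remark: the three starting materials are taken as purchased; the atom numbering of the plan is used throughout.

**Step 1**
Reactants: 1 2-bromo-6-nitroanisole (1-bromo-2-methoxy-3-nitrobenzene); 2 phenol
Product: 3 2-methoxy-1-nitro-3-phenoxybenzene
Conditions: CuI (10 mol %), picolinic acid (20 mol %), K3PO4, DMSO, 90 °C
Reagents that add atoms: none
Why: Ullmann-type copper-catalysed diaryl ether synthesis; the CuI/picolinic acid system accepts an ortho substituent next to the C–Br bond, the meta nitro group makes the bromide electron-poor, and neither partner carries a second halogen that could compete.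

**Step 2**
Reactants: 3 2-methoxy-1-nitro-3-phenoxybenzene
Product: 4 2-methoxy-3-phenoxyaniline
Conditions: H2 (1 atm), 10% Pd/C, EtOAc–EtOH, rt
Reagents that add atoms: none
Why: Catalytic hydrogenation of an aromatic nitro group to the aniline; the molecule is still halogen-free, so nothing else is reducible under these conditions.

**Step 3**
Reactants: 4 2-methoxy-3-phenoxyaniline; 5 bromine
Product: 7 4,5,6-tribromo-3-(2,4-dibromophenoxy)-2-methoxyaniline, via tribromoaniline 6 (not isolated)
Conditions: Br2 (6.5 equiv), AcOH, 15 °C, dark; then Fe powder (5 mol %), 60 °C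
Reagents that add atoms: bromine (compound 5), BrBr
Why: Five consecutive electrophilic aromatic brominations, each through an arenium ion; the closest known reaction type is the exhaustive bromination of anilines (aniline to 2,4,6-tribromoaniline) combined with iron-catalysed ring bromination of diaryl ethers. No ring is closed and no stereocentre is formed. At 15 °C the free NH2 at C3 should send bromine to C6 (para) and C4 (ortho) and the ether oxygen to C4′, giving 6. FeBr3 formed in the flask (trivalent iron) and gentle heating should then carry the two slow sites, C2′ (ortho to the ether oxygen) and C5 (para to OMe, the last C–H of ring A, between two bromines). The selectivity needed is complete filling of ring A with a stop at 2′,4′ on ring B: the first is secured because NH2 occupies C3, the site that OMe would otherwise offer to bromine, so every remaining C–H of ring A is a wanted one; the second because C6′ is meta to both ring-B bromines and ortho to an oxygen whose other aryl group is by then fully substituted and bulky, so it should lag behind C5 and C2′, and the bromine charge is kept to a small excess and followed by HPLC.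

**Step 4**
Reactants: 7 4,5,6-tribromo-3-(2,4-dibromophenoxy)-2-methoxyaniline
Product: 9 1,2,3-tribromo-4-(2,4-dibromophenoxy)-5-methoxybenzene, via diazonium hydrogen sulfate 8 (not isolated)
Conditions: NaNO2, conc. H2SO4, AcOH, 0–10 °C; then 50% aq H3PO2, Cu2O (cat.), 0 °C to rt
Reagents that add atoms: none
Why: Diazotisation followed by hydrodediazoniation (reductive deamination with hypophosphorous acid); nitrosylsulfuric acid made from NaNO2 in H2SO4 is the standard way to diazotise weakly basic, ortho-flanked polyhaloanilines, and H3PO2 with a trace of Cu2O then replaces N2 by hydrogen through an aryl radical chain that leaves the aryl bromides and both ethers untouched.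

**Compound list**
1 | 2-bromo-6-nitroanisole (1-bromo-2-methoxy-3-nitrobenzene) | COc1c(Br)cccc1[N+](=O)[O-] | starting material
2 | phenol | Oc1ccccc1 | starting material
3 | 2-methoxy-1-nitro-3-phenoxybenzene | COc1c(Oc2ccccc2)cccc1[N+](=O)[O-] | intermediate
4 | 2-methoxy-3-phenoxyaniline | COc1c(N)cccc1Oc1ccccc1 | intermediate
5 | bromine | BrBr | starting material
6 | 4,6-dibromo-3-(4-bromophenoxy)-2-methoxyaniline (formed in the flask in step 3) | COc1c(N)c(Br)cc(Br)c1Oc1ccc(Br)cc1 | intermediate
7 | 4,5,6-tribromo-3-(2,4-dibromophenoxy)-2-methoxyaniline | COc1c(N)c(Br)c(Br)c(Br)c1Oc1ccc(Br)cc1Br | intermediate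
8 | 4,5,6-tribromo-3-(2,4-dibromophenoxy)-2-methoxybenzenediazonium hydrogen sulfate (formed in the flask in step 4) | COc1c([N+]#N)c(Br)c(Br)c(Br)c1Oc1ccc(Br)cc1Br.OS(=O)(=O)[O-] | intermediate
9 | 1,2,3-tribromo-4-(2,4-dibromophenoxy)-5-methoxybenzene | COc1cc(Br)c(Br)c(Br)c1Oc1ccc(Br)cc1Br | target

Total step count: 4. Longest linear sequence: 4 steps.

**Steps most likely to fail**

1. Step 3. The five substitutions differ widely in rate. The likely failure is stalling before C5, which sits between two bromines and is activated only by a methoxy group twisted out of conjugation by its two ortho neighbours. Forcing it may start substitution at C6′ or acid cleavage of the methyl ether by the HBr formed. The fallback sets out from 3 and comes back at 7. It lets a free phenol carry the slow ring-A site before the amine exists.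
   - BBr3 in CH2Cl2 (−78 to 0 °C) should demethylate 3 to 2-nitro-6-phenoxyphenol F1.
   - Br2 (3.2 equiv) in AcOH at 20 to 50 °C should brominate para to the hydroxyl (the future C5, both ortho sites being occupied) and at C4′ and C2′, giving 4-bromo-2-(2,4-dibromophenoxy)-6-nitrophenol F2. The nitro group keeps C4 and C6 inert and protects the ring from oxidation.
   - MeI and K2CO3 in DMF should restore the methyl ether as 5-bromo-1-(2,4-dibromophenoxy)-2-methoxy-3-nitrobenzene F3.
   - H2 over sulfided 5% Pt/C in EtOAc should reduce the nitro group without C–Br hydrogenolysis to 5-bromo-3-(2,4-dibromophenoxy)-2-methoxyaniline F4.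
   - Br2 (2.1 equiv) in AcOH at 20 °C then has only the amine-activated C4 and C6 left and should give 7.

2. Step 4. The likely failure is loss of the diazonium ion before it is reduced. Diazotisation of the weakly basic, doubly flanked amine may be incomplete. In the diazonium ion the ortho methoxy group and the ortho and para bromines are open to displacement by water, and hydrogen transfer to the hindered aryl radical may be slow. The fallback sets out from 7 and comes back at 9. It traps the diazonium ion with iodide in a nearly water-free medium and removes the iodine by a polar step.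
   - NaNO2, KI and p-TsOH·H2O in MeCN at 10 to 20 °C should give 4,5,6-tribromo-3-(2,4-dibromophenoxy)-2-methoxybenzenediazonium 4-methylbenzenesulfonate F5.
   - Iodide captures F5 at once to give 1,2,3-tribromo-4-(2,4-dibromophenoxy)-6-iodo-5-methoxybenzene F6.
   - iPrMgCl·LiCl in THF at −78 °C should exchange only the C–I bond to give [2,3,4-tribromo-5-(2,4-dibromophenoxy)-6-methoxyphenyl]magnesium chloride F7.
   - MeOH protonates F7 at that temperature to 9.

3. Step 1. The likely failure is slow copper turnover at a bromide flanked by the methoxy group. Long heating then allows phenoxide to attack the nitro-activated methyl ether and allows reductive loss of bromine. The fallback sets out from 1 and comes back at 3. It makes ring A the oxygen nucleophile.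
   - Miyaura borylation of 1 (B2pin2, Pd(dppf)Cl2, KOAc, dioxane, 90 °C) should give 2-(2-methoxy-3-nitrophenyl)-4,4,5,5-tetramethyl-1,3,2-dioxaborolane F8.
   - Oxidation (30% H2O2, NaOH, THF–H2O, 0 °C) should give 2-methoxy-3-nitrophenol F9.
   - Metal-free O-arylation of F9 with diphenyliodonium triflate (KOtBu, THF, rt), which is little affected by ortho substituents, should give 3.

**Further compounds**
F1 | step 3 | 2-nitro-6-phenoxyphenol | Oc1c(Oc2ccccc2)cccc1[N+](=O)[O-]
F2 | step 3 | 4-bromo-2-(2,4-dibromophenoxy)-6-nitrophenol | Oc1c(Oc2ccc(Br)cc2Br)cc(Br)cc1[N+](=O)[O-]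
F3 | step 3 | 5-bromo-1-(2,4-dibromophenoxy)-2-methoxy-3-nitrobenzene | COc1c(Oc2ccc(Br)cc2Br)cc(Br)cc1[N+](=O)[O-]
F4 | step 3 | 5-bromo-3-(2,4-dibromophenoxy)-2-methoxyaniline | COc1c(N)cc(Br)cc1Oc1ccc(Br)cc1Br
F5 | step 4 | 4,5,6-tribromo-3-(2,4-dibromophenoxy)-2-methoxybenzenediazonium 4-methylbenzenesulfonate | COc1c([N+]#N)c(Br)c(Br)c(Br)c1Oc1ccc(Br)cc1Br.Cc1ccc(cc1)S(=O)(=O)[O-]
F6 | step 4 | 1,2,3-tribromo-4-(2,4-dibromophenoxy)-6-iodo-5-methoxybenzene | COc1c(I)c(Br)c(Br)c(Br)c1Oc1ccc(Br)cc1Br
F7 | step 4 | [2,3,4-tribromo-5-(2,4-dibromophenoxy)-6-methoxyphenyl]magnesium chloride | COc1c([Mg]Cl)c(Br)c(Br)c(Br)c1Oc1ccc(Br)cc1Br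
F8 | step 1 | 2-(2-methoxy-3-nitrophenyl)-4,4,5,5-tetramethyl-1,3,2-dioxaborolane | COc1c(B2OC(C)(C)C(C)(C)O2)cccc1[N+](=O)[O-]
F9 | step 1 | 2-methoxy-3-nitrophenol | COc1c(O)cccc1[N+](=O)[O-]
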